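Begin with the slowness. The south-east flask, the one asked about, needs 1.5 h to reach 6.1% of target, while the north-west flask, with twice the second substrate, needs 2.50 h to reach 6.0%. Those readings put the time ratio near 1.67, an order in c(second substrate) of about minus 0.737. Read this as a resting state: second substrate holds part of the catalyst in a bound form.

all flasks: starting material 0.37 M; free catalyst 0.1 mol%

|  | second substrate | coupling partner | remark |
|---|---|---|---|
| south-east | 1 equiv | 1.3 equiv | the very flask that is asked about, followed so far |
| north-west | 2 equiv | 1.3 equiv | run made earlier |
| flask | 1.00 equiv | 1.30 equiv |  |

south-east run (percent of the starting material charged)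

| time / min | target / % |
|---|---|
| 8.00 | 0.9 |
| 20.0 | 1.6 |
| 40.0 | 3.1 |
| 90.0 | 6.1 |

north-west run (percent of the starting material charged)

| time / h | target / % |
|---|---|
| 0.500 | 1.4 |
| 1.33 | 3.4 |
| 2.50 | 6.0 |
| 4.00 | 8.8 |

(readings scatter by 0.3 percentage points)

* factor on the rate of making target when 5.0% of the starting material are converted if free catalyst is charged twice over
* factor on the rate when 5.0% of the starting material are converted if free catalyst is charged at 0.5 mol% instead

- the earlier runs were read with a standard deviation of 0.3 percentage points
- no earlier run changes the charge of free catalyst; that part of a forecast is a guess

Now turn the question round. One way for the rate to leave proportion with the catalyst charge is that extra catalyst changes what each catalyst unit meets, by drawing down c(second substrate); at a negative order that would push the rate above proportion, not below it. So reckon the holding fraction: the catalyst loading over the equivalents of second substrate, the share of second substrate taken if every catalyst unit bound it. It is 0.100% at the present charge and 0.500% at 0.5 mol%. Even that larger fraction moves the rate by about 0.368% at the order read above. At 5.0% conversion the reagents stand nearly alike at these charges, so my reckoning is plain proportion: a factor of 2 and of 5.00. It assumes catalyst units act singly, which no run tests.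

The forecast, 1.9 and 4.5, lies a little lower than this reckoning, since its author chose to “shade the estimates a little below linear”. The simulation gives 2.00 and 5.01.

    starting material + free catalyst ⇌ catalyst intermediate A (K = 0.980 M⁻¹, k = 0.170 M⁻¹ s⁻¹)
    coupling partner + catalyst intermediate A ⇌ free catalyst + target (K = 18.0, k = 0.590 M⁻¹ s⁻¹)
    second substrate + free catalyst ⇌ catalyst intermediate B (K = 8.30 M⁻¹, k = 0.290 M⁻¹ s⁻¹)
    coupling partner + catalyst intermediate B → free catalyst + second product (k = 0.0270 M⁻¹ s⁻¹)

In the flask, free catalyst has a half-life of 0.22 min by the forward step to catalyst intermediate A alone at 4.00 h, far shorter than the 10 h of starting material by that same forward step at 1.88 h. Catalyst intermediate B holds 65.6% of the catalyst in the flask at 2.00 h, where the holding fraction is 0.100%; with a holding fraction of 0.500% in the flask charged at 0.5 mol%, free catalyst there stands at 30.1% at 5.0% conversion, against 30.0% in the flask.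

The runs are simulated for substances that don't exist; noise was put on by code.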